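## Retrosynthetic overview

1. The target is a 5,5'-linked dimer of two mirror-image trans-1-aryl-1,2-dihydronaphthalene-2,3-dicarboxylic acids; the last two steps remove four tert-butyl esters and eight benzyl ethers from 21.
2. The C5–C5' biaryl bond is the last C–C bond made: Suzuki–Miyaura coupling of the (1R,2S)-bromide 14 with the (1S,2R)-boronate 20, so the mirror-image pairing is fixed by the choice of partners.
3. Each dihydronaphthalene ring is closed before the coupling, one per enantiomeric series, by intramolecular aldol condensation (C3–C4) of a 2-(diarylmethyl)succinate onto an ortho-aldehyde; C2 is set trans by equilibration.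
4. C1 is set by rhodium/chiral-diene-catalysed 1,4-addition of arylboronic acid 8 to the achiral bromo-cinnamate 7, run once with each ligand antipode.
5. Cinnamate 7 comes from 2-bromo-4,5-dihydroxybenzaldehyde by selective benzylation, Heck reaction, haloperoxidase-catalysed ortho-bromination, benzylation and acetalisation.

Assumption: the SMILES fixes (1R,2S) in one half and (1S,2R) in the other (each half trans, the halves mirror images) and leaves the biaryl axis undefined; the route delivers this heterochiral dimer without axial control, the two senses of the axis being mirror images of each other.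

## Route

Step 1
Reactants: 1 2-bromo-4,5-dihydroxybenzaldehyde
Product: 2 4-(benzyloxy)-2-bromo-5-hydroxybenzaldehyde
Conditions: BnBr (1.05 equiv), NaHCO3 (1.5 equiv), DMF, 40 °C
Reagents that add atoms: benzyl bromide, BrCc1ccccc1
Why: Williamson ether synthesis in which the 4-OH, para to the formyl group, is by far the more acidic phenol, so the weak base ionises and benzylates it alone.

Step 2
Reactants: 2 4-(benzyloxy)-2-bromo-5-hydroxybenzaldehyde; 3 tert-butyl acrylate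
Product: 4 tert-butyl (2E)-3-[5-(benzyloxy)-2-formyl-4-hydroxyphenyl]prop-2-enoate
Conditions: Pd(OAc)2 (3 mol%), P(o-tol)3 (6 mol%), NaOAc (2 equiv), DMF, 110 °C
Reagents that add atoms: none
Why: Mizoroki–Heck reaction of an aryl bromide activated by the ortho-formyl group, with syn insertion and syn β-hydride elimination giving the E-cinnamate.

Step 3
Reactants: 4 tert-butyl (2E)-3-[5-(benzyloxy)-2-formyl-4-hydroxyphenyl]prop-2-enoate
Product: 5 tert-butyl (2E)-3-[5-(benzyloxy)-3-bromo-2-formyl-4-hydroxyphenyl]prop-2-enoate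
Conditions: vanadium-dependent haloperoxidase (chloroperoxidase of Curvularia inaequalis), KBr (1.5 equiv), H2O2 (1.1 equiv, slow feed), citrate buffer pH 5/MeCN 7:3, 25 °C
Reagents that add atoms: potassium bromide, [K+].[Br-]
Why: Enzymatic electrophilic aromatic bromination in which the haloperoxidase oxidises bromide with H2O2 to hypobromous acid at a low steady concentration; this attacks the only free position ortho to the phenol (para is blocked), leaves the electron-poor acrylate alone, and no Dakin oxidation occurs because the OH is meta to the aldehyde.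

Step 4
Reactants: 5 tert-butyl (2E)-3-[5-(benzyloxy)-3-bromo-2-formyl-4-hydroxyphenyl]prop-2-enoate
Product: 6 tert-butyl (2E)-3-[4,5-bis(benzyloxy)-3-bromo-2-formylphenyl]prop-2-enoate
Conditions: BnBr (1.3 equiv), K2CO3 (1.5 equiv), DMF, 50 °C
Reagents that add atoms: benzyl bromide, BrCc1ccccc1
Why: Williamson ether synthesis on the phenoxide, the aldehyde having no α-hydrogen and the tert-butyl ester being inert to carbonate.

Step 5
Reactants: 6 tert-butyl (2E)-3-[4,5-bis(benzyloxy)-3-bromo-2-formylphenyl]prop-2-enoate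
Product: 7 tert-butyl (2E)-3-[4,5-bis(benzyloxy)-3-bromo-2-(dimethoxymethyl)phenyl]prop-2-enoate
Conditions: HC(OMe)3 (5 equiv), MeOH, PPTS (10 mol%), 50 °C
Reagents that add atoms: trimethyl orthoformate, COC(OC)OC; methanol, CO
Why: Acid-catalysed acetalisation driven by the orthoformate as water scavenger, masking the aldehyde against aryl–rhodium addition and against the ester enolate used later.

Step 6
Reactants: 7 tert-butyl (2E)-3-[4,5-bis(benzyloxy)-3-bromo-2-(dimethoxymethyl)phenyl]prop-2-enoate; 8 3,4-bis(benzyloxy)phenylboronic acid (2 equiv)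
Product: 9 tert-butyl (3R)-3-[4,5-bis(benzyloxy)-3-bromo-2-(dimethoxymethyl)phenyl]-3-[3,4-bis(benzyloxy)phenyl]propanoate
Conditions: [RhCl(C2H4)2]2 (2.5 mol%), (1S,4S)-2,5-diphenylbicyclo[2.2.2]octa-2,5-diene (5.5 mol%), KOH (0.5 equiv), 1,4-dioxane/H2O 10:1, 50 °C
Reagents that add atoms: none
Why: Hayashi–Miyaura asymmetric 1,4-addition in which the aryl–rhodium species adds to the β-carbon of the tert-butyl cinnamate on the face selected by the C2-symmetric diene, setting the diaryl-methine centre (3R expected with this antipode, to be confirmed by X-ray or chiroptical correlation; since both antipodes of the adduct are needed, a reversed sense would only exchange the ligands of steps 6 and 10), while the acetal and the aryl bromide are inert.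

Step 7
Reactants: 9 tert-butyl (3R)-3-[4,5-bis(benzyloxy)-3-bromo-2-(dimethoxymethyl)phenyl]-3-[3,4-bis(benzyloxy)phenyl]propanoate; 10 tert-butyl bromoacetate
Product: 11 di-tert-butyl 2-{(R)-[4,5-bis(benzyloxy)-3-bromo-2-(dimethoxymethyl)phenyl][3,4-bis(benzyloxy)phenyl]methyl}butanedioate (both C2 epimers)
Conditions: LiN(iPr)2 (1.15 equiv), THF, −78 °C; then 10 (1.3 equiv), −78 to −30 °C
Reagents that add atoms: none
Why: Ester enolate alkylation (SN2) with a reactive α-bromo ester builds the succinate; the new centre is formed as a mixture on purpose because it is equilibrated in step 9, and the aryl bromide has no ortho hydrogen so it cannot give an aryne.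

Step 8
Reactants: 11 di-tert-butyl 2-{(R)-[4,5-bis(benzyloxy)-3-bromo-2-(dimethoxymethyl)phenyl][3,4-bis(benzyloxy)phenyl]methyl}butanedioate
Product: 12 di-tert-butyl 2-{(R)-[4,5-bis(benzyloxy)-3-bromo-2-formylphenyl][3,4-bis(benzyloxy)phenyl]methyl}butanedioate (both C2 epimers)
Conditions: PPTS (0.2 equiv), acetone/H2O 9:1, 50 °C
Reagents that add atoms: water, O
Why: Mild acid-catalysed acetal hydrolysis that frees the aldehyde while tert-butyl esters and benzyl ethers are untouched.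

Step 9
Reactants: 12 di-tert-butyl 2-{(R)-[4,5-bis(benzyloxy)-3-bromo-2-formylphenyl][3,4-bis(benzyloxy)phenyl]methyl}butanedioate
Product: 14 di-tert-butyl (1R,2S)-6,7-bis(benzyloxy)-1-[3,4-bis(benzyloxy)phenyl]-5-bromo-1,2-dihydronaphthalene-2,3-dicarboxylate, via 4-hydroxytetralin aldol adduct 13 (not isolated)
Conditions: KOtBu (1.2 equiv), t-BuOH/THF 1:1, 0 °C to rt; AcOH; then DBU (0.2 equiv), CH2Cl2, rt
Reagents that add atoms: none
Why: Intramolecular aldol condensation (Stobbe-type, E1cB dehydration) in which the succinate CH2 enolate closes the six-membered ring on the aldehyde and loss of water gives the arene-conjugated ester irreversibly (the competing five-ring aldol from C2 is reversible and cannot dehydrate); C2, alpha to an ester, equilibrates to the trans arrangement with both groups pseudoaxial, so C1 (R) dictates C2 (S), and tert-butyl esters resist saponification and lactonisation.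

Step 10
Reactants: 7 tert-butyl (2E)-3-[4,5-bis(benzyloxy)-3-bromo-2-(dimethoxymethyl)phenyl]prop-2-enoate; 8 3,4-bis(benzyloxy)phenylboronic acid (2 equiv)
Product: 15 tert-butyl (3S)-3-[4,5-bis(benzyloxy)-3-bromo-2-(dimethoxymethyl)phenyl]-3-[3,4-bis(benzyloxy)phenyl]propanoate
Conditions: [RhCl(C2H4)2]2 (2.5 mol%), (1R,4R)-2,5-diphenylbicyclo[2.2.2]octa-2,5-diene (5.5 mol%), KOH (0.5 equiv), 1,4-dioxane/H2O 10:1, 50 °C
Reagents that add atoms: none
Why: The same Hayashi–Miyaura asymmetric 1,4-addition with the antipodal diene, which delivers the aryl group to the opposite enoate face and gives the 3S centre.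

Step 11
Reactants: 15 tert-butyl (3S)-3-[4,5-bis(benzyloxy)-3-bromo-2-(dimethoxymethyl)phenyl]-3-[3,4-bis(benzyloxy)phenyl]propanoate; 10 tert-butyl bromoacetate
Product: 16 di-tert-butyl 2-{(S)-[4,5-bis(benzyloxy)-3-bromo-2-(dimethoxymethyl)phenyl][3,4-bis(benzyloxy)phenyl]methyl}butanedioate (both C2 epimers)
Conditions: LiN(iPr)2 (1.15 equiv), THF, −78 °C; then 10 (1.3 equiv), −78 to −30 °C
Reagents that add atoms: none
Why: Ester enolate alkylation (SN2) as in step 7, the C2 mixture again being corrected later.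

Step 12
Reactants: 16 di-tert-butyl 2-{(S)-[4,5-bis(benzyloxy)-3-bromo-2-(dimethoxymethyl)phenyl][3,4-bis(benzyloxy)phenyl]methyl}butanedioate
Product: 17 di-tert-butyl 2-{(S)-[4,5-bis(benzyloxy)-3-bromo-2-formylphenyl][3,4-bis(benzyloxy)phenyl]methyl}butanedioate (both C2 epimers)
Conditions: PPTS (0.2 equiv), acetone/H2O 9:1, 50 °C
Reagents that add atoms: water, O
Why: Mild acid-catalysed acetal hydrolysis as in step 8.

Step 13
Reactants: 17 di-tert-butyl 2-{(S)-[4,5-bis(benzyloxy)-3-bromo-2-formylphenyl][3,4-bis(benzyloxy)phenyl]methyl}butanedioate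
Product: 19 di-tert-butyl (1S,2R)-6,7-bis(benzyloxy)-1-[3,4-bis(benzyloxy)phenyl]-5-bromo-1,2-dihydronaphthalene-2,3-dicarboxylate, via mirror-image 4-hydroxytetralin aldol adduct 18 (not isolated)
Conditions: KOtBu (1.2 equiv), t-BuOH/THF 1:1, 0 °C to rt; AcOH; then DBU (0.2 equiv), CH2Cl2, rt
Reagents that add atoms: none
Why: Intramolecular aldol condensation with E1cB dehydration and thermodynamic trans equilibration as in step 9, so C1 (S) dictates C2 (R).

Step 14
Reactants: 19 di-tert-butyl (1S,2R)-6,7-bis(benzyloxy)-1-[3,4-bis(benzyloxy)phenyl]-5-bromo-1,2-dihydronaphthalene-2,3-dicarboxylate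
Product: 20 di-tert-butyl (1S,2R)-6,7-bis(benzyloxy)-1-[3,4-bis(benzyloxy)phenyl]-5-(4,4,5,5-tetramethyl-1,3,2-dioxaborolan-2-yl)-1,2-dihydronaphthalene-2,3-dicarboxylate
Conditions: B2pin2 (1.5 equiv), PdCl2(dppf) (5 mol%), KOAc (3 equiv), 1,4-dioxane, 90 °C
Reagents that add atoms: bis(pinacolato)diboron, CC1(C)OB(OC1(C)C)B1OC(C)(C)C(C)(C)O1
Why: Miyaura borylation under weakly basic acetate conditions, precedented for 1-bromo-2-alkoxynaphthalene-type halides, which touches neither the esters nor the stereocentres.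

Step 15
Reactants: 14 di-tert-butyl (1R,2S)-6,7-bis(benzyloxy)-1-[3,4-bis(benzyloxy)phenyl]-5-bromo-1,2-dihydronaphthalene-2,3-dicarboxylate; 20 di-tert-butyl (1S,2R)-6,7-bis(benzyloxy)-1-[3,4-bis(benzyloxy)phenyl]-5-(4,4,5,5-tetramethyl-1,3,2-dioxaborolan-2-yl)-1,2-dihydronaphthalene-2,3-dicarboxylate
Product: 21 tetra-tert-butyl (1R,2S,1'S,2'R)-6,6',7,7'-tetrakis(benzyloxy)-1,1'-bis[3,4-bis(benzyloxy)phenyl]-1,1',2,2'-tetrahydro-[5,5'-binaphthalene]-2,2',3,3'-tetracarboxylate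
Conditions: Pd(OAc)2 (5 mol%), SPhos (10 mol%), K3PO4 (3 equiv), toluene/H2O 10:1, 90 °C
Reagents that add atoms: none
Why: Suzuki–Miyaura cross-coupling with a bulky biaryl dialkylphosphine that tolerates a tetra-ortho-substituted, 2-alkoxy-1-naphthyl-type pairing; only the mirror-image pairing can form because bromide and boronate come from opposite series, no sp3 centre is touched, the two senses of the new axis are mirror images so one diastereomer results, and any minor enantiomer from steps 6 and 10 ends up in separable homochiral diastereomers.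

Step 16
Reactants: 21 tetra-tert-butyl (1R,2S,1'S,2'R)-6,6',7,7'-tetrakis(benzyloxy)-1,1'-bis[3,4-bis(benzyloxy)phenyl]-1,1',2,2'-tetrahydro-[5,5'-binaphthalene]-2,2',3,3'-tetracarboxylate
Product: 22 (1R,2S,1'S,2'R)-6,6',7,7'-tetrakis(benzyloxy)-1,1'-bis[3,4-bis(benzyloxy)phenyl]-1,1',2,2'-tetrahydro-[5,5'-binaphthalene]-2,2',3,3'-tetracarboxylic acid
Conditions: CF3CO2H/CH2Cl2 1:3, 0 °C to rt
Reagents that add atoms: none
Why: Acidolysis of tert-butyl esters through the tert-butyl cation (lost as isobutene), which avoids any basic hydrolysis that could move the double bond or epimerise C2, while aryl benzyl ethers survive dilute trifluoroacetic acid.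

Step 17
Reactants: 22 (1R,2S,1'S,2'R)-6,6',7,7'-tetrakis(benzyloxy)-1,1'-bis[3,4-bis(benzyloxy)phenyl]-1,1',2,2'-tetrahydro-[5,5'-binaphthalene]-2,2',3,3'-tetracarboxylic acid
Product: 23 (1R,2S,1'S,2'R)-1,1'-bis(3,4-dihydroxyphenyl)-6,6',7,7'-tetrahydroxy-1,1',2,2'-tetrahydro-[5,5'-binaphthalene]-2,2',3,3'-tetracarboxylic acid (CNP0242074.1)
Conditions: BCl3 (1 M in CH2Cl2, 20 equiv), pentamethylbenzene (24 equiv), CH2Cl2, −78 to −40 °C; MeOH quench; reverse-phase chromatography under argon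
Reagents that add atoms: none
Why: Lewis-acid debenzylation of aryl benzyl ethers with pentamethylbenzene as a non-basic benzyl-cation scavenger, run cold so that the conjugated alkene, the acids and the two trans stereodiads are untouched and the catechols are never exposed to base or hydrogenation.

## Compound list

1 | 2-bromo-4,5-dihydroxybenzaldehyde | O=Cc1cc(O)c(O)cc1Br | starting material
2 | 4-(benzyloxy)-2-bromo-5-hydroxybenzaldehyde | O=Cc1cc(O)c(OCc2ccccc2)cc1Br | intermediate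
3 | tert-butyl acrylate | C=CC(=O)OC(C)(C)C | starting material
4 | tert-butyl (2E)-3-[5-(benzyloxy)-2-formyl-4-hydroxyphenyl]prop-2-enoate | O=Cc1cc(O)c(OCc2ccccc2)cc1/C=C/C(=O)OC(C)(C)C | intermediate
5 | tert-butyl (2E)-3-[5-(benzyloxy)-3-bromo-2-formyl-4-hydroxyphenyl]prop-2-enoate | O=Cc1c(Br)c(O)c(OCc2ccccc2)cc1/C=C/C(=O)OC(C)(C)C | intermediate
6 | tert-butyl (2E)-3-[4,5-bis(benzyloxy)-3-bromo-2-formylphenyl]prop-2-enoate | O=Cc1c(Br)c(OCc2ccccc2)c(OCc2ccccc2)cc1/C=C/C(=O)OC(C)(C)C | intermediate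
7 | tert-butyl (2E)-3-[4,5-bis(benzyloxy)-3-bromo-2-(dimethoxymethyl)phenyl]prop-2-enoate | COC(OC)c1c(Br)c(OCc2ccccc2)c(OCc2ccccc2)cc1/C=C/C(=O)OC(C)(C)C | intermediate
8 | 3,4-bis(benzyloxy)phenylboronic acid | OB(O)c1ccc(OCc2ccccc2)c(OCc2ccccc2)c1 | starting material
9 | tert-butyl (3R)-3-[4,5-bis(benzyloxy)-3-bromo-2-(dimethoxymethyl)phenyl]-3-[3,4-bis(benzyloxy)phenyl]propanoate | CC(C)(C)OC(=O)C[C@H](c1ccc(OCc2ccccc2)c(OCc2ccccc2)c1)c1cc(OCc2ccccc2)c(OCc2ccccc2)c(Br)c1C(OC)OC | intermediate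
10 | tert-butyl bromoacetate | BrCC(=O)OC(C)(C)C | starting material
11 | di-tert-butyl 2-{(R)-[4,5-bis(benzyloxy)-3-bromo-2-(dimethoxymethyl)phenyl][3,4-bis(benzyloxy)phenyl]methyl}butanedioate (C2 epimers) | CC(C)(C)OC(=O)CC(C(=O)OC(C)(C)C)[C@H](c1ccc(OCc2ccccc2)c(OCc2ccccc2)c1)c1cc(OCc2ccccc2)c(OCc2ccccc2)c(Br)c1C(OC)OC | intermediate
12 | di-tert-butyl 2-{(R)-[4,5-bis(benzyloxy)-3-bromo-2-formylphenyl][3,4-bis(benzyloxy)phenyl]methyl}butanedioate (C2 epimers) | CC(C)(C)OC(=O)CC(C(=O)OC(C)(C)C)[C@H](c1ccc(OCc2ccccc2)c(OCc2ccccc2)c1)c1cc(OCc2ccccc2)c(OCc2ccccc2)c(Br)c1C=O | intermediate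
13 | di-tert-butyl (1R)-6,7-bis(benzyloxy)-1-[3,4-bis(benzyloxy)phenyl]-5-bromo-4-hydroxy-1,2,3,4-tetrahydronaphthalene-2,3-dicarboxylate (aldol adduct, not isolated, isomers at C2 to C4) | O=C(OC(C)(C)C)C1C(O)c2c(cc(OCc3ccccc3)c(OCc3ccccc3)c2Br)[C@@H](c2ccc(OCc3ccccc3)c(OCc3ccccc3)c2)C1C(=O)OC(C)(C)C | intermediate
14 | di-tert-butyl (1R,2S)-6,7-bis(benzyloxy)-1-[3,4-bis(benzyloxy)phenyl]-5-bromo-1,2-dihydronaphthalene-2,3-dicarboxylate | O=C(OC(C)(C)C)C1=Cc2c(cc(OCc3ccccc3)c(OCc3ccccc3)c2Br)[C@@H](c2ccc(OCc3ccccc3)c(OCc3ccccc3)c2)[C@@H]1C(=O)OC(C)(C)C | intermediate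
15 | tert-butyl (3S)-3-[4,5-bis(benzyloxy)-3-bromo-2-(dimethoxymethyl)phenyl]-3-[3,4-bis(benzyloxy)phenyl]propanoate | CC(C)(C)OC(=O)C[C@@H](c1ccc(OCc2ccccc2)c(OCc2ccccc2)c1)c1cc(OCc2ccccc2)c(OCc2ccccc2)c(Br)c1C(OC)OC | intermediate
16 | di-tert-butyl 2-{(S)-[4,5-bis(benzyloxy)-3-bromo-2-(dimethoxymethyl)phenyl][3,4-bis(benzyloxy)phenyl]methyl}butanedioate (C2 epimers) | CC(C)(C)OC(=O)CC(C(=O)OC(C)(C)C)[C@@H](c1ccc(OCc2ccccc2)c(OCc2ccccc2)c1)c1cc(OCc2ccccc2)c(OCc2ccccc2)c(Br)c1C(OC)OC | intermediate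
17 | di-tert-butyl 2-{(S)-[4,5-bis(benzyloxy)-3-bromo-2-formylphenyl][3,4-bis(benzyloxy)phenyl]methyl}butanedioate (C2 epimers) | CC(C)(C)OC(=O)CC(C(=O)OC(C)(C)C)[C@@H](c1ccc(OCc2ccccc2)c(OCc2ccccc2)c1)c1cc(OCc2ccccc2)c(OCc2ccccc2)c(Br)c1C=O | intermediate
18 | di-tert-butyl (1S)-6,7-bis(benzyloxy)-1-[3,4-bis(benzyloxy)phenyl]-5-bromo-4-hydroxy-1,2,3,4-tetrahydronaphthalene-2,3-dicarboxylate (aldol adduct, not isolated, isomers at C2 to C4) | O=C(OC(C)(C)C)C1C(O)c2c(cc(OCc3ccccc3)c(OCc3ccccc3)c2Br)[C@H](c2ccc(OCc3ccccc3)c(OCc3ccccc3)c2)C1C(=O)OC(C)(C)C | intermediate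
19 | di-tert-butyl (1S,2R)-6,7-bis(benzyloxy)-1-[3,4-bis(benzyloxy)phenyl]-5-bromo-1,2-dihydronaphthalene-2,3-dicarboxylate | O=C(OC(C)(C)C)C1=Cc2c(cc(OCc3ccccc3)c(OCc3ccccc3)c2Br)[C@H](c2ccc(OCc3ccccc3)c(OCc3ccccc3)c2)[C@H]1C(=O)OC(C)(C)C | intermediate
20 | di-tert-butyl (1S,2R)-6,7-bis(benzyloxy)-1-[3,4-bis(benzyloxy)phenyl]-5-(4,4,5,5-tetramethyl-1,3,2-dioxaborolan-2-yl)-1,2-dihydronaphthalene-2,3-dicarboxylate | O=C(OC(C)(C)C)C1=Cc2c(cc(OCc3ccccc3)c(OCc3ccccc3)c2B3OC(C)(C)C(C)(C)O3)[C@H](c2ccc(OCc3ccccc3)c(OCc3ccccc3)c2)[C@H]1C(=O)OC(C)(C)C | intermediate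
21 | tetra-tert-butyl (1R,2S,1'S,2'R)-6,6',7,7'-tetrakis(benzyloxy)-1,1'-bis[3,4-bis(benzyloxy)phenyl]-1,1',2,2'-tetrahydro-[5,5'-binaphthalene]-2,2',3,3'-tetracarboxylate | O=C(OC(C)(C)C)C1=Cc2c(cc(OCc3ccccc3)c(OCc3ccccc3)c2-c2c(OCc3ccccc3)c(OCc3ccccc3)cc3c2C=C(C(=O)OC(C)(C)C)[C@H](C(=O)OC(C)(C)C)[C@H]3c2ccc(OCc3ccccc3)c(OCc3ccccc3)c2)[C@@H](c2ccc(OCc3ccccc3)c(OCc3ccccc3)c2)[C@@H]1C(=O)OC(C)(C)C | intermediate
22 | (1R,2S,1'S,2'R)-6,6',7,7'-tetrakis(benzyloxy)-1,1'-bis[3,4-bis(benzyloxy)phenyl]-1,1',2,2'-tetrahydro-[5,5'-binaphthalene]-2,2',3,3'-tetracarboxylic acid | O=C(O)C1=Cc2c(cc(OCc3ccccc3)c(OCc3ccccc3)c2-c2c(OCc3ccccc3)c(OCc3ccccc3)cc3c2C=C(C(=O)O)[C@H](C(=O)O)[C@H]3c2ccc(OCc3ccccc3)c(OCc3ccccc3)c2)[C@@H](c2ccc(OCc3ccccc3)c(OCc3ccccc3)c2)[C@@H]1C(=O)O | intermediate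
23 | (1R,2S,1'S,2'R)-1,1'-bis(3,4-dihydroxyphenyl)-6,6',7,7'-tetrahydroxy-1,1',2,2'-tetrahydro-[5,5'-binaphthalene]-2,2',3,3'-tetracarboxylic acid | O=C(O)C1=Cc2c(cc(O)c(O)c2-c2c(O)c(O)cc3c2C=C(C(=O)O)[C@H](C(=O)O)[C@H]3c2ccc(O)c(O)c2)[C@@H](c2ccc(O)c(O)c2)[C@@H]1C(=O)O | target

## Step count and risks

Total steps: 17. Longest linear sequence: 13 (steps 1–5, 10–13, 14, 15, 16, 17).

**Risk 1, step 15 (hindered Suzuki coupling of base-sensitive partners).** The fallback is a base-free, copper- and fluoride-promoted Stille coupling. It sets out from 19 (in place of step 14) and 14 and comes back at 21. Bromide 19 is stannylated with Me3SnSnMe3 and Pd(PPh3)4 in toluene at 100 °C to give di-tert-butyl (1S,2R)-6,7-bis(benzyloxy)-1-[3,4-bis(benzyloxy)phenyl]-5-(trimethylstannyl)-1,2-dihydronaphthalene-2,3-dicarboxylate F1. This is coupled with 14 using Pd(PPh3)4, CuI and CsF in DMF at 45 °C. The copper-assisted transmetalation tolerates ortho crowding, and no phosphate or water is present to attack the boron partner or C2.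

**Risk 2, step 6 (and its twin, step 10; 1,4-arylation of an ortho-substituted cinnamate may be slow or poorly selective).** The fallback makes the C–H bond rather than the C–aryl bond at the stereocentre. It sets out from 7 and comes back at 9 (and at 15 with the antipodal ligand). A Heck arylation of 7 with 1,2-bis(benzyloxy)-4-iodobenzene (Pd(OAc)2, Bu4NCl, NaHCO3, DMF, 90 °C; the C–I bond reacts before the hindered, electron-rich C–Br bond) gives, by syn insertion and syn elimination, tert-butyl (2Z)-3-[4,5-bis(benzyloxy)-3-bromo-2-(dimethoxymethyl)phenyl]-3-[3,4-bis(benzyloxy)phenyl]prop-2-enoate F2. Copper hydride asymmetric conjugate reduction of F2 (Cu(OAc)2 5 mol%, (R)- or (S)-DTBM-SEGPHOS, diethoxy(methyl)silane, t-BuOH, toluene, rt) then sets the centre, the ortho-substituted aryl group being clearly differentiated from the unhindered one.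

**Risk 3, step 9 (and its twin, step 13; alkoxide-mediated condensation could move the double bond or erode C1).** The fallback separates ring closure from dehydration and avoids alkoxide. It sets out from 12 and comes back at 14. Kinetic deprotonation of the less hindered succinate CH2 with LiN(SiMe3)2 in THF at −78 °C, quenched with AcOH, gives the aldol adduct 13, which is now isolated. Mesylation (MsCl, Et3N, CH2Cl2, 0 °C) gives di-tert-butyl (1R)-6,7-bis(benzyloxy)-1-[3,4-bis(benzyloxy)phenyl]-5-bromo-4-[(methylsulfonyl)oxy]-1,2,3,4-tetrahydronaphthalene-2,3-dicarboxylate F3. DBU (2.2 equiv) in toluene at rt to 40 °C eliminates the sulfonate (E1cB) and equilibrates C2 to trans, giving 14. The mirror series runs the same way from 17 through isolated 18 and di-tert-butyl (1S)-6,7-bis(benzyloxy)-1-[3,4-bis(benzyloxy)phenyl]-5-bromo-4-[(methylsulfonyl)oxy]-1,2,3,4-tetrahydronaphthalene-2,3-dicarboxylate F4 to 19.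

## Further compounds

F1 | step 15 | di-tert-butyl (1S,2R)-6,7-bis(benzyloxy)-1-[3,4-bis(benzyloxy)phenyl]-5-(trimethylstannyl)-1,2-dihydronaphthalene-2,3-dicarboxylate | O=C(OC(C)(C)C)C1=Cc2c(cc(OCc3ccccc3)c(OCc3ccccc3)c2[Sn](C)(C)C)[C@H](c2ccc(OCc3ccccc3)c(OCc3ccccc3)c2)[C@H]1C(=O)OC(C)(C)C
F2 | step 6 | tert-butyl (2Z)-3-[4,5-bis(benzyloxy)-3-bromo-2-(dimethoxymethyl)phenyl]-3-[3,4-bis(benzyloxy)phenyl]prop-2-enoate | CC(C)(C)OC(=O)/C=C(\c1cc(OCc2ccccc2)c(OCc2ccccc2)c(Br)c1C(OC)OC)c1ccc(OCc2ccccc2)c(OCc2ccccc2)c1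
F3 | step 9 | di-tert-butyl (1R)-6,7-bis(benzyloxy)-1-[3,4-bis(benzyloxy)phenyl]-5-bromo-4-[(methylsulfonyl)oxy]-1,2,3,4-tetrahydronaphthalene-2,3-dicarboxylate | O=C(OC(C)(C)C)C1C(OS(C)(=O)=O)c2c(cc(OCc3ccccc3)c(OCc3ccccc3)c2Br)[C@@H](c2ccc(OCc3ccccc3)c(OCc3ccccc3)c2)C1C(=O)OC(C)(C)C
F4 | step 13 | di-tert-butyl (1S)-6,7-bis(benzyloxy)-1-[3,4-bis(benzyloxy)phenyl]-5-bromo-4-[(methylsulfonyl)oxy]-1,2,3,4-tetrahydronaphthalene-2,3-dicarboxylate | O=C(OC(C)(C)C)C1C(OS(C)(=O)=O)c2c(cc(OCc3ccccc3)c(OCc3ccccc3)c2Br)[C@H](c2ccc(OCc3ccccc3)c(OCc3ccccc3)c2)C1C(=O)OC(C)(C)C
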